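The constants put the fourth exchange ahead of the third, 0.087 /M/min against 0.020 /M/min, so the share asked for depends on how far the complex with three exchanged goes on once made.

    starting complex + incoming ligand → leaving ligand + complex with one exchanged (k1 = 0.18 /M/min)
    complex with one exchanged + incoming ligand → leaving ligand + complex with two exchanged (k2 = 0.12 /M/min)
    complex with two exchanged + incoming ligand → leaving ligand + complex with three exchanged (k3 = 0.020 /M/min)
    complex with three exchanged + incoming ligand → leaving ligand + complex with four exchanged (k4 = 0.087 /M/min)
    2 starting complex → homo dimer (k5 = 0.029 /M/min)

the same everywhere: leaving ligand 5.00 equiv
- Saturday's: starting complex 0.050 M (fed, over 1.00 d); incoming ligand 0.500 equiv; time 2.0 d; a stirred flask in which starting complex is dosed at a steady rate over 1.00 d without added volume, worked up at 2.0 d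
- Monday's: starting complex 0.050 M; incoming ligand 0.500 equiv; one stirred flow tank at steady state, fed with the mixture as stated, mean residence time 2.0 d
- Tuesday's: starting complex 0.050 M; incoming ligand 0.500 equiv (fed, over 1.00 d); time 2.0 d; all but incoming ligand at the start; incoming ligand goes in evenly over 1.00 d, the run ends at 2.0 d
- Wednesday's: starting complex 0.050 M; incoming ligand 0.500 equiv; time 2.0 d; a closed flask charged with all of it at once and left for 2.0 d

- the set-up with the highest share of complex with three exchanged in all that became complex with three exchanged or complex with four exchanged, at the outlet or at the end ("none" if the first two lie within 2 percentage points) (Saturday's / Monday's / Tuesday's / Wednesday's / none)
- share of complex with three exchanged in all that became complex with three exchanged or complex with four exchanged, at the outlet or at the end, Saturday's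
- share of complex with three exchanged in all that became complex with three exchanged or complex with four exchanged, at the outlet or at the end, Monday's
- share of complex with three exchanged in all that became complex with three exchanged or complex with four exchanged, at the outlet or at the end, Tuesday's
- share of complex with three exchanged in all that became complex with three exchanged or complex with four exchanged, at the outlet or at the end, Wednesday's

- percent here means starting complex units held: one homo dimer counts as two
- where a step has two of a species, its rate is k times that concentration squared, and two are used at each turn
- the stated concentrations are those of everything mixed, before any reaction; amounts are the same in each set-up
- the feed brings no volume worth counting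
- run time (Saturday's): 2.0 d

1. The reckoning here is for Wednesday's closed flask and goes no further. Its clock is the exposure, meaning the incoming ligand concentration summed over time. On this clock each exchange runs at its own constant, however the ligand falls.

2. While exposure is small, each exchange adds one power of it. The complex with four exchanged over the complex with three exchanged then comes to the count divided by 4, and the share is 1/(1 + count/4).

3. First way to the count: incoming ligand, the limiting reagent at 0.500 equiv, meets starting complex held at its charge and lasts 0.0772 d. That gives 0.242 lifetimes of the complex with three exchanged, and a share of 94.3%.

4. Second way: set the homo dimer and the later exchanges aside and let the first exchange take the ligand. In this picture, spending 0.500 equiv leaves a fraction of 0.500 of the starting complex, which is one half-life on the exposure clock. Half-lives on this clock scale with the constants, so the complex with three exchanged lives 0.483 of its own half-lives meanwhile. The count of its lifetimes during the spending of the ligand comes to 0.335 and gives a share of 92.3%.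

5. The two part, 0.335 against 0.242. The first way cheats, since it holds starting complex at its charge while that complex is being used, which shortens the ligand's reckoned life. The second count is kept, and with it a share of 92.3%.

The forecast gives Wednesday's, with 85%, 62.4%, 77% and 90.5% for Saturday's to Wednesday's, on the grounds that “the limited ligand is used up fastest and earliest in the all-at-once batch”. For Wednesday's its figure is lower than the share reckoned here.

The simulation gives Wednesday's, with 77.0%, 62.4%, 77.2% and 91.3%.

Wednesday's share, read back through the rule, means a count of 0.381, a little above the 0.335 reckoned. The count stays this small because the incoming ligand is used up, with 0% of its charge standing at 2.00 d: with the ligand held at its charge, Wednesday's share falls from 91.3% to 13.3%.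

With 0.200 equiv of incoming ligand in the same closed flask, the count is 0.108, which gives a share of 97.4%. The simulation gives 96.5%.

The numbers of this flask stand for no real mixture, and the outcome is calculated.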